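**Plan**

1. Daucane numbering is used: C1 (quaternary, CH3), C2, C3, C4 (O-acyl, isopropyl), C5 (ring-fusion H), C6 (OH), C7, C8 (CH3)/C9 (epoxide), C10; β is the face of the C1 methyl.
2. Retrosynthesis: the benzyl ether, the C8–C9 epoxide oxygen and the C4–O acyl bond are removed first (giving dauc-8-ene-4β,6α-diol 21). Then C6–OH goes back to the ketone and C8=C9 back to C9=C10 through the 7,9-dien-6-one. Last, C1–C5 and C7–C8 are cut together, with C5 reconnected to the C4 oxygen as an epoxide.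
3. Enabling feature: the C6 oxygen flanked by C5 and C7 is an oxyallyl unit lying across the cycloheptane from the four-carbon unit C1–C10–C9–C8 (a diene). The C4 oxygen next to C5 is the remnant of an epoxide, and C2–C3 of the cyclopentane is a three-atom tether. An epoxy enol silane (4+3) cycloaddition therefore closes both rings of an acyclic chain at once.
4. Forward: iodoalkene, Negishi coupling, carboalumination/diene coupling, Sharpless epoxide, methyl ketone, enol silane; the (4+3) step forms the five- and seven-membered rings together. Then alkene transposition (dehydrogenation, 1,4-hydrogenation), C6 reduction, C4 acylation, epoxidation, debenzylation.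
5. Stereochemistry: C4 from the Sharpless epoxidation (retained), C5 by inversion at the opened epoxide carbon, C1 from the cycloaddition topology (trans fusion), C6 by hydroxyl-delivered hydride, C8/C9 by hydroxyl-directed epoxidation.

Key step: step 10

Remark: the target is read as (1R,4R,5S,6S,8R,9S)-8,9-epoxy-6-hydroxydaucan-4-yl vanillate (4β-O-acyl, 5αH, 6α-OH, 8α,9α-epoxide); compounds 1, 4, 8 and 23 are taken as purchasable.

Step 1
Reactants: 1 4-methylpent-2-yn-1-ol
Product: 3 (Z)-3-iodo-4-methylpent-2-en-1-ol, via cyclic sodium alkenylalanate 2 (not isolated)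
Conditions: NaAlH2(OCH2CH2OMe)2, THF, 0 → 23 °C; then I2, THF, −78 → 0 °C
Reagents that add atoms: iodine (II)
Why: Hydroxyl-directed trans-hydroalumination of the propargylic alcohol places aluminum on C3 cis to the CH2O group in a five-membered alanate, and iodinolysis with retention should give the (Z)-3-iodoallylic alcohol (hydroalumination–iodination).

Step 2
Reactants: 3 (Z)-3-iodo-4-methylpent-2-en-1-ol; 4 (4-bromobut-1-yn-1-yl)trimethylsilane
Product: 6 (E)-3-(propan-2-yl)-7-(trimethylsilyl)hept-2-en-6-yn-1-ol, via [4-(trimethylsilyl)but-3-yn-1-yl]zinc bromide 5 (not isolated)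
Conditions: 4, Zn dust, LiCl, THF, 50 °C; then 3, Pd(OAc)2 (2 mol%), SPhos (4 mol%), THF, 25 °C
Reagents that add atoms: none
Why: Negishi sp2–sp3 coupling of the alkenyl iodide with the primary alkylzinc proceeds with retention of alkene geometry and faster than protonation of the zinc reagent by the free hydroxyl, so the new chain should end up cis to CH2OH and the isopropyl group trans (E).

Step 3
Reactants: 6 (E)-3-(propan-2-yl)-7-(trimethylsilyl)hept-2-en-6-yn-1-ol
Product: 7 (E)-3-(propan-2-yl)hept-2-en-6-yn-1-ol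
Conditions: K2CO3 (cat.), MeOH, 23 °C
Reagents that add atoms: none
Why: Base-mediated methanolysis of the alkynyl C–Si bond (protodesilylation) frees the terminal alkyne without touching the allylic alcohol.

Step 4
Reactants: 7 (E)-3-(propan-2-yl)hept-2-en-6-yn-1-ol; 8 (E)-1-bromoprop-1-ene
Product: 10 (2E,6E,8E)-6-methyl-3-(propan-2-yl)deca-2,6,8-trien-1-ol, via alkenyldimethylalane 9 (not isolated)
Conditions: AlMe3 (3 equiv), Cp2ZrCl2 (0.25 equiv), CH2Cl2, 0 → 23 °C; then 8, ZnCl2 (1 equiv), Pd(PPh3)4 (5 mol%), THF, 23 °C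
Reagents that add atoms: trimethylaluminum (C[Al](C)C)
Why: Zirconium-catalysed Negishi carboalumination adds CH3 and Al syn across the terminal alkyne (CH3 on the internal carbon), and the alkenylalane then undergoes palladium-catalysed alkenyl–alkenyl cross-coupling with retention at both partners, which should fix the (6E,8E)-diene with the tether trans to the propenyl group.

Step 5
Reactants: 10 (2E,6E,8E)-6-methyl-3-(propan-2-yl)deca-2,6,8-trien-1-ol
Product: 11 [(2R,3R)-3-[(3E,5E)-3-methylhepta-3,5-dien-1-yl]-3-(propan-2-yl)oxiran-2-yl]methanol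
Conditions: Ti(OiPr)4 (10 mol%), D-(−)-diethyl tartrate (12 mol%), t-BuOOH, 4 Å molecular sieves, CH2Cl2, −20 °C
Reagents that add atoms: tert-butyl hydroperoxide (CC(C)(C)OO)
Why: Sharpless asymmetric epoxidation acts only on the allylic alcohol alkene (3,3-disubstituted E-allylic alcohols are a favourable class) and with D-(−)-tartrate should deliver oxygen to the face that gives the (2R,3R)-epoxide, the same sense that turns geraniol into its (2R,3R)-epoxide, which sets the future C4 and C5.

Step 6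
Reactants: 11 [(2R,3R)-3-[(3E,5E)-3-methylhepta-3,5-dien-1-yl]-3-(propan-2-yl)oxiran-2-yl]methanol
Product: 12 (2S,3R)-3-[(3E,5E)-3-methylhepta-3,5-dien-1-yl]-3-(propan-2-yl)oxirane-2-carbaldehyde
Conditions: Dess–Martin periodinane, pyridine, CH2Cl2, 0 → 23 °C
Reagents that add atoms: none
Why: Dess–Martin oxidation converts the primary alcohol into the aldehyde under buffered conditions that leave the epoxide and the diene intact.

Step 7
Reactants: 12 (2S,3R)-3-[(3E,5E)-3-methylhepta-3,5-dien-1-yl]-3-(propan-2-yl)oxirane-2-carbaldehyde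
Product: 13 1-[(2R,3R)-3-[(3E,5E)-3-methylhepta-3,5-dien-1-yl]-3-(propan-2-yl)oxiran-2-yl]ethan-1-ol (mixture of carbinol epimers)
Conditions: MeMgBr, THF, −78 °C
Reagents that add atoms: methylmagnesium bromide (C[Mg]Br)
Why: Grignard 1,2-addition to the aldehyde at low temperature is much faster than epoxide opening, and the new carbinol centre, formed as a mixture, is removed in the next step.

Step 8
Reactants: 13 1-[(2R,3R)-3-[(3E,5E)-3-methylhepta-3,5-dien-1-yl]-3-(propan-2-yl)oxiran-2-yl]ethan-1-ol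
Product: 14 1-[(2S,3R)-3-[(3E,5E)-3-methylhepta-3,5-dien-1-yl]-3-(propan-2-yl)oxiran-2-yl]ethan-1-one
Conditions: Dess–Martin periodinane, pyridine, CH2Cl2, 0 → 23 °C
Reagents that add atoms: none
Why: Dess–Martin oxidation of the secondary alcohol gives the α,β-epoxy methyl ketone without epimerising the oxirane carbons.

Step 9
Reactants: 14 1-[(2S,3R)-3-[(3E,5E)-3-methylhepta-3,5-dien-1-yl]-3-(propan-2-yl)oxiran-2-yl]ethan-1-one
Product: 15 triethyl({1-[(2S,3R)-3-[(3E,5E)-3-methylhepta-3,5-dien-1-yl]-3-(propan-2-yl)oxiran-2-yl]ethenyl}oxy)silane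
Conditions: KN(SiMe3)2, Et3SiCl, THF, −78 °C
Reagents that add atoms: chlorotriethylsilane (CC[Si](Cl)(CC)CC)
Why: Kinetic enolisation can only take place at the methyl group (the oxiranyl α-hydrogen is not removed), and O-silylation should give the 2-silyloxyallyl epoxide (silyl enol ether formation).

Step 10
Reactants: 15 triethyl({1-[(2S,3R)-3-[(3E,5E)-3-methylhepta-3,5-dien-1-yl]-3-(propan-2-yl)oxiran-2-yl]ethenyl}oxy)silane
Product: 16 (3R,3aR,6R,8aR)-6,8a-dimethyl-3-(propan-2-yl)-3-[(triethylsilyl)oxy]-2,3,3a,5,6,8a-hexahydroazulen-4(1H)-one (trans-fused; 4β-OSiEt3, 5αH, 8βH, 9-ene, 6-one)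
Conditions: Et3SiOTf (0.2 equiv), CH2Cl2, −78 °C; Et3N quench
Reagents that add atoms: none
Why: Proposed new method: Et3SiOTf silylates the epoxide oxygen; the C–O bond at the carbon carrying the 2-silyloxyvinyl group (future C5) is displaced with inversion by the 1,1-disubstituted diene terminus (future C1) while the developing 2-silyloxyallyl cation is captured at its CH2 end (C7) by the other diene terminus (C8), and transfer of the silyl group from the resulting oxocarbenium ion to the tertiary alkoxide releases the C6 ketone, the C4 silyl ether and the catalyst. The closest known reactions are the silyl triflate-promoted (4+3) cycloadditions of epoxy enol silanes with furans, inter- and intramolecular and stereospecific with inversion at the opened carbon, and Lewis acid-mediated intramolecular (4+3) cycloadditions of alkoxyallyl cations with tethered acyclic butadienes; an acyclic diene that forms a quaternary centre and a trisubstituted epoxide are new for this process. The cyclopentane closes by 5-exo attack of the diene on the epoxide carbon through the C2–C3 tether, and the cycloheptenone closes by the (4+3) union of C5–C6–C7 with C1–C10–C9–C8 (formally 7-endo closure of the enol silane onto the allyl cation). C4 keeps the configuration of the Sharpless epoxide because its C–O bond is not broken; C5 is set by the backside displacement; C1 is set by an extended transition state in which the silyloxy-bearing C6 points away from the (E)-diene whose tether is the outside substituent, which should give the trans ring fusion; C8 (8βH, methyl cis to the tether) is transient. The step needs ionisation at C5–O and not at the tertiary C4–O (secured by allyl-type assistance of the enol silane and the intramolecular nucleophile at −78 °C), (4+3) closure in preference to 6-endo cation–olefin or (3+2) closure (secured by the three-atom tether and the methyl group that stabilises charge at C8), and the extended over the compact topology.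

Step 11
Reactants: 16 (3R,3aR,6R,8aR)-6,8a-dimethyl-3-(propan-2-yl)-3-[(triethylsilyl)oxy]-2,3,3a,5,6,8a-hexahydroazulen-4(1H)-one
Product: 18 (3R,3aR,8aR)-6,8a-dimethyl-3-(propan-2-yl)-3-[(triethylsilyl)oxy]-2,3,3a,8a-tetrahydroazulen-4(1H)-one, via trimethylsilyl dienol ether 17 (not isolated)
Conditions: LiN(iPr)2, Me3SiCl, THF, −78 °C; then Pd(OAc)2 (1.1 equiv), MeCN, 23 °C
Reagents that add atoms: none
Why: Saegusa–Ito oxidation: kinetic deprotonation occurs at the C7 methylene and not at the hindered C5 methine, and the palladium enolate formed from the C6=C7 enol silane has its only β-hydrogen at C8, so β-hydride elimination should give the 7,9-dien-6-one.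

Step 12
Reactants: 18 (3R,3aR,8aR)-6,8a-dimethyl-3-(propan-2-yl)-3-[(triethylsilyl)oxy]-2,3,3a,8a-tetrahydroazulen-4(1H)-one
Product: 19 (3R,3aR,8aR)-6,8a-dimethyl-3-(propan-2-yl)-3-[(triethylsilyl)oxy]-2,3,3a,5,8,8a-hexahydroazulen-4(1H)-one
Conditions: (η6-naphthalene)Cr(CO)3 (20 mol%), H2 (50 atm), THF, 45 °C
Reagents that add atoms: none
Why: Arene–Cr(CO)3-catalysed 1,4-hydrogenation adds H2 to the termini (C7 and C10) of the ring-locked s-cis diene through an η4-diene chromium dihydride and leaves the C8=C9 alkene, while the s-trans enone unit and isolated alkenes are not reduced.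

Step 13
Reactants: 19 (3R,3aR,8aR)-6,8a-dimethyl-3-(propan-2-yl)-3-[(triethylsilyl)oxy]-2,3,3a,5,8,8a-hexahydroazulen-4(1H)-one
Product: 20 (3R,3aR,8aR)-3-hydroxy-6,8a-dimethyl-3-(propan-2-yl)-2,3,3a,5,8,8a-hexahydroazulen-4(1H)-one
Conditions: HF·pyridine, pyridine, THF, 0 → 23 °C
Reagents that add atoms: none
Why: Buffered fluoride cleavage of the tertiary silyl ether under weakly acidic conditions avoids retro-aldol cleavage and conjugation of the β,γ-enone (silyl ether deprotection).

Step 14
Reactants: 20 (3R,3aR,8aR)-3-hydroxy-6,8a-dimethyl-3-(propan-2-yl)-2,3,3a,5,8,8a-hexahydroazulen-4(1H)-one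
Product: 21 (3R,3aS,4S,8aR)-6,8a-dimethyl-3-(propan-2-yl)-1,2,3,3a,4,5,8,8a-octahydroazulene-3,4-diol (dauc-8-ene-4β,6α-diol)
Conditions: Me4NBH(OAc)3, MeCN/AcOH, −30 → 0 °C
Reagents that add atoms: none
Why: Evans–Saksena reduction: the C4 hydroxyl exchanges onto boron and delivers hydride intramolecularly to the β face of the C6 carbonyl, which should give the 6α-alcohol anti to the 4β-oxygen.

Step 15
Reactants: 21 (3R,3aS,4S,8aR)-6,8a-dimethyl-3-(propan-2-yl)-1,2,3,3a,4,5,8,8a-octahydroazulene-3,4-diol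
Product: 22 (3R,3aS,4S,8aR)-6,8a-dimethyl-3-(propan-2-yl)-4-[(triethylsilyl)oxy]-1,2,3,3a,4,5,8,8a-octahydroazulen-3-ol
Conditions: Et3SiCl, imidazole, DMF, 0 °C
Reagents that add atoms: chlorotriethylsilane (CC[Si](Cl)(CC)CC)
Why: Silylation with a silyl chloride and imidazole discriminates the secondary hydroxyl from the hindered tertiary one.

Step 16
Reactants: 22 (3R,3aS,4S,8aR)-6,8a-dimethyl-3-(propan-2-yl)-4-[(triethylsilyl)oxy]-1,2,3,3a,4,5,8,8a-octahydroazulen-3-ol; 23 4-(benzyloxy)-3-methoxybenzoic acid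
Product: 26 (3R,3aS,4S,8aR)-4-hydroxy-6,8a-dimethyl-3-(propan-2-yl)-1,2,3,3a,4,5,8,8a-octahydroazulen-3-yl 4-(benzyloxy)-3-methoxybenzoate, via acid chloride 24 (not isolated), via triethylsilyl-protected ester 25 (not isolated)
Conditions: 23, (COCl)2, DMF (cat.), CH2Cl2, 23 °C, evaporate; 22, n-BuLi, THF, −78 °C, then 24, −78 → 0 °C; then PPTS, MeOH, 0 °C
Reagents that add atoms: none
Why: Acylation of a lithium tertiary alkoxide by an aroyl chloride (addition–elimination) is the standard way to esterify a hindered tertiary alcohol; the trans 4β/6α arrangement and the low temperature should disfavour O-to-O silyl shift, and mild acid methanolysis then removes the secondary silyl ether without cleaving the hindered aryl ester.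

Step 17
Reactants: 26 (3R,3aS,4S,8aR)-4-hydroxy-6,8a-dimethyl-3-(propan-2-yl)-1,2,3,3a,4,5,8,8a-octahydroazulen-3-yl 4-(benzyloxy)-3-methoxybenzoate
Product: 27 (1R,4R,5S,6S,8R,9S)-8,9-epoxy-6-hydroxydaucan-4-yl 4-(benzyloxy)-3-methoxybenzoate (8α,9α-epoxide)
Conditions: VO(acac)2 (5 mol%), t-BuOOH, CH2Cl2, 0 → 23 °C
Reagents that add atoms: tert-butyl hydroperoxide (CC(C)(C)OO)
Why: Vanadium-catalysed hydroxyl-directed epoxidation: the 6α-hydroxyl binds the vanadium alkyl peroxide and delivers oxygen to the α face of the homoallylic C8=C9 alkene, which is also the face away from the β C1 methyl.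

Step 18
Reactants: 27 (1R,4R,5S,6S,8R,9S)-8,9-epoxy-6-hydroxydaucan-4-yl 4-(benzyloxy)-3-methoxybenzoate
Product: 28 (1R,4R,5S,6S,8R,9S)-8,9-epoxy-6-hydroxydaucan-4-yl 4-hydroxy-3-methoxybenzoate (target)
Conditions: H2 (1 atm), Pd/C, EtOAc, 23 °C
Reagents that add atoms: none
Why: Catalytic hydrogenolysis cleaves the aryl benzyl ether under neutral conditions to which the non-benzylic trisubstituted epoxide and the hindered ester should be stable.

**Compound list**

1 | 4-methylpent-2-yn-1-ol | CC(C)C#CCO | starting material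
2 | cyclic sodium alkenylalanate (five-membered O–Al–C3=C2–C1 ring, two 2-methoxyethoxy groups on Al) | CC(C)C1=CCO[Al-]1(OCCOC)OCCOC.[Na+] | intermediate
3 | (Z)-3-iodo-4-methylpent-2-en-1-ol | CC(C)/C(I)=C/CO | intermediate
4 | (4-bromobut-1-yn-1-yl)trimethylsilane | C[Si](C)(C)C#CCCBr | starting material
5 | [4-(trimethylsilyl)but-3-yn-1-yl]zinc bromide | C[Si](C)(C)C#CCC[Zn]Br | intermediate
6 | (E)-3-(propan-2-yl)-7-(trimethylsilyl)hept-2-en-6-yn-1-ol | CC(C)/C(CCC#C[Si](C)(C)C)=C/CO | intermediate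
7 | (E)-3-(propan-2-yl)hept-2-en-6-yn-1-ol | CC(C)/C(CCC#C)=C/CO | intermediate
8 | (E)-1-bromoprop-1-ene | C/C=C/Br | starting material
9 | alkenyldimethylalane Me2Al–CH=C(CH3)–CH2CH2–C(iPr)=CH–CH2–OAlMe2 (Al cis to CH3; 2E) | C[Al](C)/C=C(\C)CC/C(C(C)C)=C\CO[Al](C)C | intermediate
10 | (2E,6E,8E)-6-methyl-3-(propan-2-yl)deca-2,6,8-trien-1-ol | CC(C)/C(CC/C(C)=C/C=C/C)=C/CO | intermediate
11 | [(2R,3R)-3-[(3E,5E)-3-methylhepta-3,5-dien-1-yl]-3-(propan-2-yl)oxiran-2-yl]methanol | OC[C@H]1O[C@@]1(C(C)C)CC/C(C)=C/C=C/C | intermediate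
12 | (2S,3R)-3-[(3E,5E)-3-methylhepta-3,5-dien-1-yl]-3-(propan-2-yl)oxirane-2-carbaldehyde | O=C[C@H]1O[C@@]1(C(C)C)CC/C(C)=C/C=C/C | intermediate
13 | 1-[(2R,3R)-3-[(3E,5E)-3-methylhepta-3,5-dien-1-yl]-3-(propan-2-yl)oxiran-2-yl]ethan-1-ol (carbinol epimers) | CC(O)[C@H]1O[C@@]1(C(C)C)CC/C(C)=C/C=C/C | intermediate
14 | 1-[(2S,3R)-3-[(3E,5E)-3-methylhepta-3,5-dien-1-yl]-3-(propan-2-yl)oxiran-2-yl]ethan-1-one | CC(=O)[C@H]1O[C@@]1(C(C)C)CC/C(C)=C/C=C/C | intermediate
15 | triethyl({1-[(2S,3R)-3-[(3E,5E)-3-methylhepta-3,5-dien-1-yl]-3-(propan-2-yl)oxiran-2-yl]ethenyl}oxy)silane | C=C(O[Si](CC)(CC)CC)[C@H]1O[C@@]1(C(C)C)CC/C(C)=C/C=C/C | intermediate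
16 | (3R,3aR,6R,8aR)-6,8a-dimethyl-3-(propan-2-yl)-3-[(triethylsilyl)oxy]-2,3,3a,5,6,8a-hexahydroazulen-4(1H)-one | CC[Si](CC)(CC)O[C@@]1(C(C)C)CC[C@]2(C)C=C[C@H](C)CC(=O)[C@H]21 | intermediate
17 | trimethylsilyl dienol ether of 16 (C6=C7 enol silane; 3R,3aS,6S,8aR) | CC[Si](CC)(CC)O[C@@]1(C(C)C)CC[C@]2(C)C=C[C@H](C)C=C(O[Si](C)(C)C)[C@H]21 | intermediate
18 | (3R,3aR,8aR)-6,8a-dimethyl-3-(propan-2-yl)-3-[(triethylsilyl)oxy]-2,3,3a,8a-tetrahydroazulen-4(1H)-one | CC[Si](CC)(CC)O[C@@]1(C(C)C)CC[C@]2(C)C=CC(C)=CC(=O)[C@H]21 | intermediate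
19 | (3R,3aR,8aR)-6,8a-dimethyl-3-(propan-2-yl)-3-[(triethylsilyl)oxy]-2,3,3a,5,8,8a-hexahydroazulen-4(1H)-one | CC[Si](CC)(CC)O[C@@]1(C(C)C)CC[C@]2(C)CC=C(C)CC(=O)[C@H]21 | intermediate
20 | (3R,3aR,8aR)-3-hydroxy-6,8a-dimethyl-3-(propan-2-yl)-2,3,3a,5,8,8a-hexahydroazulen-4(1H)-one | O[C@@]1(C(C)C)CC[C@]2(C)CC=C(C)CC(=O)[C@H]21 | intermediate
21 | (3R,3aS,4S,8aR)-6,8a-dimethyl-3-(propan-2-yl)-1,2,3,3a,4,5,8,8a-octahydroazulene-3,4-diol | O[C@@]1(C(C)C)CC[C@]2(C)CC=C(C)C[C@H](O)[C@H]21 | intermediate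
22 | (3R,3aS,4S,8aR)-6,8a-dimethyl-3-(propan-2-yl)-4-[(triethylsilyl)oxy]-1,2,3,3a,4,5,8,8a-octahydroazulen-3-ol | O[C@@]1(C(C)C)CC[C@]2(C)CC=C(C)C[C@H](O[Si](CC)(CC)CC)[C@H]21 | intermediate
23 | 4-(benzyloxy)-3-methoxybenzoic acid | COc1cc(C(=O)O)ccc1OCc1ccccc1 | starting material
24 | 4-(benzyloxy)-3-methoxybenzoyl chloride | COc1cc(C(=O)Cl)ccc1OCc1ccccc1 | intermediate
25 | (3R,3aS,4S,8aR)-6,8a-dimethyl-3-(propan-2-yl)-4-[(triethylsilyl)oxy]-1,2,3,3a,4,5,8,8a-octahydroazulen-3-yl 4-(benzyloxy)-3-methoxybenzoate | COc1cc(C(=O)O[C@@]2(C(C)C)CC[C@]3(C)CC=C(C)C[C@H](O[Si](CC)(CC)CC)[C@H]32)ccc1OCc1ccccc1 | intermediate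
26 | (3R,3aS,4S,8aR)-4-hydroxy-6,8a-dimethyl-3-(propan-2-yl)-1,2,3,3a,4,5,8,8a-octahydroazulen-3-yl 4-(benzyloxy)-3-methoxybenzoate | COc1cc(C(=O)O[C@@]2(C(C)C)CC[C@]3(C)CC=C(C)C[C@H](O)[C@H]32)ccc1OCc1ccccc1 | intermediate
27 | (1R,4R,5S,6S,8R,9S)-8,9-epoxy-6-hydroxydaucan-4-yl 4-(benzyloxy)-3-methoxybenzoate | COc1cc(C(=O)O[C@@]2(C(C)C)CC[C@]3(C)C[C@@H]4O[C@]4(C)C[C@H](O)[C@H]32)ccc1OCc1ccccc1 | intermediate
28 | (1R,4R,5S,6S,8R,9S)-8,9-epoxy-6-hydroxydaucan-4-yl 4-hydroxy-3-methoxybenzoate | COc1cc(C(=O)O[C@@]2(C(C)C)CC[C@]3(C)C[C@@H]4O[C@]4(C)C[C@H](O)[C@H]32)ccc1O | target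

**Totals and risks**

Total step count: 18. Longest linear sequence: 18 steps (from 1; the acid 23 enters in step 16).

Steps most likely to fail:

Step 10 (proposed method). The epoxide may ionise at the tertiary C4–O bond and undergo a semipinacol shift, the cation may close in the 6-endo or (3+2) sense, or the compact topology may give the cis-fused adduct. The fallback is the classical oxyallyl cation route, which uses known chemistry, sets out from 14 and returns at 16. SmI2 (samarium diiodide) in THF/MeOH at −90 °C cleaves the Cα–O bond of the epoxy ketone and should give (S,7E,9E)-4-hydroxy-7-methyl-4-(propan-2-yl)undeca-7,9-dien-2-one F1 with the carbinol centre untouched. Et3SiOTf/2,6-lutidine gives its triethylsilyl ether F2. The kinetic lithium enolate at the methyl group (LiN(iPr)2, −78 °C) is chlorinated with p-toluenesulfonyl chloride to the chloromethyl ketone F3. Et3N/LiClO4 in Et2O generates the oxyallyl cation by enolisation and loss of chloride, and its intramolecular (4+3) cycloaddition with the tethered butadiene returns to 16. In this variant C5 is α to the ketone and can be equilibrated, and the facial course is directed by the C4 silyloxy centre.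

Step 12. Hydrogen delivery to the hindered dienone may be slow or unselective, or the β,γ-enone may drift into conjugation. The fallback is a dissolving-metal reduction, setting out from 18 and returning at 19. Li in NH3/THF with one equivalent of t-BuOH at −78 °C should give, by electron transfer and protonation at C10, the lithium dienolate F4 (O–C6=C7, C8=C9). Kinetic protonation at C7 with solid NH4Cl at −78 °C then gives 19.

Step 16. The silyl group may migrate from the C6 oxygen to the C4 alkoxide so that the wrong oxygen is acylated, or the hindered alkoxide may be acylated incompletely. The fallback uses a protecting group that cannot migrate and a more reactive alkoxide, setting out from 21 and returning at 28. NaH/BnBr (THF/DMF, 0 °C) should give the 6-O-benzyl ether (3R,3aS,4S,8aR)-4-(benzyloxy)-6,8a-dimethyl-3-(propan-2-yl)-1,2,3,3a,4,5,8,8a-octahydroazulen-3-ol F5. KN(SiMe3)2 and then acid chloride 24 give the 4-O-aroyl ester F6. Epoxidation with m-chloroperbenzoic acid/NaHCO3 (undirected, expected from the face away from the β C1 methyl) gives the 8α,9α-epoxide F7. Hydrogenolysis (H2, Pd/C, EtOAc) removes both benzyl groups and gives 28.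

Further compounds
F1 | step 10 | (S,7E,9E)-4-hydroxy-7-methyl-4-(propan-2-yl)undeca-7,9-dien-2-one | CC(=O)C[C@](O)(C(C)C)CC/C(C)=C/C=C/C
F2 | step 10 | (S,7E,9E)-7-methyl-4-(propan-2-yl)-4-[(triethylsilyl)oxy]undeca-7,9-dien-2-one | CC(=O)C[C@](O[Si](CC)(CC)CC)(C(C)C)CC/C(C)=C/C=C/C
F3 | step 10 | (S,7E,9E)-1-chloro-7-methyl-4-(propan-2-yl)-4-[(triethylsilyl)oxy]undeca-7,9-dien-2-one | ClCC(=O)C[C@](O[Si](CC)(CC)CC)(C(C)C)CC/C(C)=C/C=C/C
F4 | step 12 | lithium 6,8a-dimethyl-3-(propan-2-yl)-3-[(triethylsilyl)oxy]-1,2,3,3a,8,8a-hexahydroazulen-4-olate (dienolate) | CC[Si](CC)(CC)O[C@@]1(C(C)C)CC[C@]2(C)CC=C(C)C=C([O-])[C@H]21.[Li+]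
F5 | step 16 | (3R,3aS,4S,8aR)-4-(benzyloxy)-6,8a-dimethyl-3-(propan-2-yl)-1,2,3,3a,4,5,8,8a-octahydroazulen-3-ol | O[C@@]1(C(C)C)CC[C@]2(C)CC=C(C)C[C@H](OCc3ccccc3)[C@H]21
F6 | step 16 | (3R,3aS,4S,8aR)-4-(benzyloxy)-6,8a-dimethyl-3-(propan-2-yl)-1,2,3,3a,4,5,8,8a-octahydroazulen-3-yl 4-(benzyloxy)-3-methoxybenzoate | COc1cc(C(=O)O[C@@]2(C(C)C)CC[C@]3(C)CC=C(C)C[C@H](OCc4ccccc4)[C@H]32)ccc1OCc1ccccc1
F7 | step 16 | (1R,4R,5S,6S,8R,9S)-6-(benzyloxy)-8,9-epoxydaucan-4-yl 4-(benzyloxy)-3-methoxybenzoate | COc1cc(C(=O)O[C@@]2(C(C)C)CC[C@]3(C)C[C@@H]4O[C@]4(C)C[C@H](OCc5ccccc5)[C@H]32)ccc1OCc1ccccc1
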